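The pitfall is the early ratio of G to L. It reads 4.34 in theta and 5.13 in delta and looks like a constant of the flask, yet theta later reaches 1.91.

| flask | J | X | temperature | remark | time |
|---|---|---|---|---|---|
| theta | 0.069 M (fed, over 6.0 h) | 0.010 M | −5 °C | run made earlier |  |
| delta | 0.069 M (fed, over 6.0 h) | 0.041 M | 10 °C | run made earlier |  |
| eta | 0.10 M (fed, over 6.0 h) | 0.0207 M | −5 °C | run made earlier |  |
| noon | 0.069 M (fed, over 6.0 h) | 0.0207 M |  | at 0 °C throughout | 3.0 d |
| dawn | 0.069 M (fed, over 6.0 h) | 0.0207 M |  | at 0 °C until 6.0 h, from then on at 20 °C | 5.0 d |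

theta run (percent of the J charged)

| time / d | G / % | L / % |
|---|---|---|
| 0.417 | 62.0 | 14.3 |
| 0.833 | 62.5 | 17.9 |
| 1.25 | 59.8 | 21.0 |
| 1.67 | 55.9 | 22.5 |
| 2.00 | 55.0 | 25.9 |
| 2.50 | 54.5 | 26.3 |
| 3.00 | 52.8 | 27.7 |

delta run (percent of the J charged)

| time / h | G / % | L / % |
|---|---|---|
| 2.50 | 23.6 | 4.6 |
| 8.00 | 59.5 | 9.9 |
| 12.0 | 55.3 | 9.7 |
| 20.0 | 51.6 | 8.7 |
| 25.0 | 48.4 | 8.4 |
| 40.0 | 42.0 | 7.2 |

eta run (percent of the J charged)

| time / d | G / % | L / % |
|---|---|---|
| 0.250 | 43.4 | 8.9 |
| 0.833 | 64.0 | 16.6 |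
| 1.25 | 60.4 | 19.4 |
| 2.00 | 55.3 | 22.0 |
| 3.00 | 52.0 | 25.5 |

(standard deviation of a reading: 0.5 percentage points)

- what is said of G includes Q
- Q is a solid; its amount is given per volume of the solution
- what was read earlier has a scatter of 0.5 percentage points, one standard deviation
- steps that have been proposed: J <-> E; J <-> G; J + X -> Z; Q <-> G; J <-> L
- percentages count the whole charge, also what has not yet gone in

1. which one finishes higher in share of G in all that became G or L or E ("neither" within 2 percentage points) (noon / dawn / neither)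
2. share of G in all that became G or L or E, noon
3. share of G in all that became G or L or E, dawn

In the first extreme, kinetic control, the early ratio stays, noon and dawn share it, and the answer is neither. In the second, thermodynamic control, each flask ends at the ratio of its last temperature. The late readings give that ratio in powers of ten, through the decade slope, the decades of G/L gained per kelvin:

delta: r = 5.83, log r = 0.766 at 10 °C; theta: log r = 0.281 at −5 °C

slope = 0.0324 /K

The real flasks should lie near the second extreme. Delta's ratio reads 6.01 at 8.00 h and 5.83 at 40.0 h, so it shows no drift beyond the scatter of the readings. Theta's ratio is still falling at its last reading, so this slope, an estimate, may read low. Noon is warmer than theta, and dawn, after its change of temperature, warmer than delta.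

For E, my own reckoning uses theta's balance. X can bind 14.5 % of the charge, so by the last readings about 5.01 % or more stands as J or E. Counted as E, that is a fraction 0.0948 of G.

noon: r = 2.77, share = 1/(1 + 1/r + 0.0948) = 68.7 %

dawn: r = 12.3, share = 85.0 %

The forecast says dawn, with 67 % and 79 %, on “G/L of about 7–12 and perhaps more E”. My dawn share of 85.0 % stands above its figure.

Dawn finishes higher, 86.0 % against 66.5 %, which puts the forecast 7 percentage points low on dawn. At 30.0 d noon's share is 66.6 %, and at 50.0 d dawn's is 86.0 %. The slope gives 0.648 decades of G/L between 0 °C and 20 °C, and noon and dawn end 0.734 decades apart.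

    J ⇌ E (K = 0.450, k = 0.0531 /h, Ea = 84.0 kJ/mol, ΔH = −2.00 kJ/mol)
    J ⇌ G (K = 4.93, k = 0.611 /h, Ea = 84.0 kJ/mol, ΔH = 0 kJ/mol)
    J + X → Z (k = 1.35 /M/h, Ea = 69.0 kJ/mol)
    Q ⇌ G, rate k4*(cs4 - [G]) while solid is left; crystals form when [G] > cs4 (solubility = 50.0 mM, k = 0.307 /h)
    J ⇌ L (K = 2.02, k = 0.112 /h, Ea = 86.0 kJ/mol, ΔH = −56.0 kJ/mol)
    (constants at 0 °C)

The neighbour, noon with 0.28 M of J, holds G 80.8 %, of which 62.9 % is solid Q, so 17.9 % is dissolved. Taking the ratio that the slope gave for 0 °C, 2.77, on dissolved G gives L 6.46 % and a share of 90.8 %. The flask gives L 7.91 % and 89.4 %.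

Readings and results were computed on assumed constants, and the scatter is random.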